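## Analysis of the target

The target is a C40 diacid made of three carbocycles: a left trans-decalin (C1–C10), a central cyclohexene (ring C: C12, C13, C14, C15, C15′, C14′) and a right trans-decalin (C1′–C10′). They are joined by the C11 methylene (C9–C11–C12) and by the E-trisubstituted alkene C13′=C12′ with its C11′ methylene (C14′–C13′=C12′–C11′–C9′). There are ten stereocentres: C4, C5, C9, C10 on the left, C12 and C14′ (cis, both S) on ring C, and C4′, C5′, C9′, C10′ on the right. The two decalins have the same relative configuration (trans fusion, side chain cis to the angular methyl, carboxyl equatorial and trans to the angular methyl) but opposite absolute sense. They are therefore quasi-enantiomers, cannot come from one chiral-pool decalin, and cannot relay chirality to each other or to ring C through the flexible links. They also differ in constitution: the right decalin has its exocyclic methylene on C8′ (the polyene-cyclisation pattern), the left one on C7. Sensitive features are four isomerisable alkenes (two exocyclic), the C14′ centre (epimerisable while it carries a carbonyl) and two neopentyl carboxyls, which are carried as silyl-protected CH2OH groups and oxidised last. The hard points are the quaternary C4, C4′ and C10 centres and the cis ring C. The strategy rests on ring B of the left decalin: the C7 methylene is 1,3 to C9 and 1,4 to C10, which as a C7 ketone is the pattern of a 2-oxygenated diene adding to a dienophile with its acceptor on C10. Bonds C5–C10 and C8–C9 can thus be made in one intramolecular cycloaddition that closes rings A and B, with a C10 ester as latent methyl and a C2 oxygen in the tether that later delivers the C4 carboxyl carbon.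

## Retrosynthetic reasoning

**Carboxyl groups.** Target 63 is traced to diol 61 and its bis-silyl ether 60. No skeletal bond is cut; the two hindered acids appear only after all organometallic steps, and one deprotection and one oxidation sequence serve both halves.

**C11′–C12′.** Compound 60 is cut between the sp3 carbon C11′ and the alkene carbon C12′, giving alkenyl iodide 49 and alkyl iodide 58 (used as borate 59). An sp3–sp2 cross-coupling tolerates the hindered, β-branched CH2 and keeps the E geometry, which is fixed beforehand by carbometalation of alkyne 47. An olefination across C12′=C13′ would not control that geometry.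

**Ring C (C12–C14′ and C15–C15′).** Alkyne 47 comes from aldehyde 46, alcohol 45 and imide 44, and 44 is the Diels–Alder adduct of diene 40 and acrylimide 43. This cut makes the ring, puts the alkene at C13=C14 and gives the cis relation of C12 and C14′ (endo rule). The auxiliary of 43 sets the absolute configuration, which the remote decalin could not do. Alkylating a preformed ring C at C12 with a C11 electrophile was rejected because it would enter anti to the C14′ substituent and give the trans isomer.

**C11–C12.** Diene 40 is cut between C11 and C12 into alkyl iodide 33 and iododiene 38. The diene geometry is fixed in 38, and the forward reaction is again an sp3–sp2 coupling through a borate (39).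

**C4–C18.** Iodide 33 is traced through 32, 31, 30 and 29 to homoallylic alcohol 28, and 28 to stannylmethyl ether 26 of allylic alcohol 25. Cutting C4–C18 as a [2,3] shift lets the C2 oxygen deliver the carbon to the face it occupies (α). That gives the equatorial carboxyl carbon and the axial methyl, which alkylation of a C4 enolate would not do reliably. The transposed C2=C3 alkene is hydrogenated while no other alkene is present, which is why the C7 ketone stays masked until 31.

**C10 methyl.** Compound 25 is traced through aldehyde 22 and ketal 20 to cycloadduct 18. The angular methyl is carried as an ester because the ester is what activates and orients the cycloaddition.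

**C5–C10 and C8–C9 (key disconnection).** Cycloadduct 18 is opened to acyclic triene ester 17. Two ring bonds and three stereocentres (C5, C9, C10) come from one stereocentre (C2) and one alkene geometry.

**Precursor 17.** 17 comes from dienone 16 and ketal 15. The Z alkylidene ester of 15 is cut at the ester carbon back to alkenyl iodide 14 (13), made by directed trans-hydroalumination of propargylic alcohol 11. Alkyne 11 is cut at C9–C11 to alkyne 9, and 9 (via 8) at C1–C2 to aldehyde 6 and allenylstannane 7, an asymmetric propargylation that sets C2. This detour through an alkyne fixes the enoate geometry by stereospecific reactions instead of by an α-branched olefination.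

**Diene part.** Aldehyde 6 comes from alcohol 5, a Heck product of iodide 3 and vinyl ketal 4, and 3 comes from alkyne 1. The Z C3=C4 geometry is set in the first step. The dienyl unit is attached before any dienophile alkene exists, so no intramolecular carbopalladation can compete, and it is attached as a ketal so that it survives the alkynide and hydride steps.

**Right decalin (C4′–C5′ and C9′–C10′).** Iodide 58 is traced through 57 and 56 to alcohol 54, the radical bicyclisation product of epoxide 53, made from farnesyl acetate 50 through 51 and 52. The C8′ methylene and the C9′ CH2O group are exactly what an epoxyfarnesyl cyclisation leaves. One Sharpless epoxidation controls the whole ent-decalin, and the temporary C3′ hydroxyl is removed afterwards.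

## Alternatives that were turned down

Alternative 1: Both quaternary centres are disconnected at once, C4–C18 and C4′–C18′, by a two-directional [2,3]-Wittig (Still) rearrangement on the assembled skeleton, giving bis(hydroxymethyl) compound A1. In the forward step an alkyllithium would have to effect two tin–lithium exchanges and two rearrangements in one flask. In its favour, one step makes two quaternary stereocentres, and on this point it is more economical than the chosen route, which uses three steps for C4 alone. Against it, both decalins must reach the union with an allylic C2 oxygen, a C3=C4 alkene and a masked ketone. The right decalin would then need a route as long as the left one, although its C8′ methylene and C4′ carbon are available directly from a polyene cyclisation. After A1 the two ring alkenes must be hydrogenated in the presence of the C13=C14 and C12′=C13′ alkenes, and any shortfall at one site gives hard-to-separate C40 mixtures. The chosen route performs the rearrangement once, early, on a small bicycle where the hydrogenation has no competitor.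

Alternative 2: The right decalin is disconnected at C4′–C5′ and C9′–C10′ on the full skeleton. A titanocene chloride with trivalent titanium (Cp2TiCl) would open a terminal epoxide of an epoxyfarnesyl chain already attached to ring C and close rings A′ and B′ to give A2. In its favour, four stereocentres and the C8′ methylene arise in one step, and the C11′–C12′ coupling is avoided; in fragment count it is the stronger plan. Against it, this is a moderate-yielding radical cascade on the most valuable intermediate. It needs a long acyclic chain to be built onto ring C, and it leaves a C3′ hydroxyl to be removed in two further late steps. The chosen route keeps this reaction but runs it first, on the C15 epoxide 53, where a moderate yield costs little and 54 can be purified and checked before it meets the left half.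

Alternative 3: The right decalin is disconnected at C5′–C10′ and C8′–C9′ as an intramolecular Diels–Alder reaction of a 1-silyloxytriene with an E enoate, giving A3. In its favour, it repeats the logic of the left half, the polarity is matched, and the C10′ methyl is present from the start, which is better than the ester-to-methyl detour on the left. Against it, the dienophile is β,β-disubstituted and forms the quaternary centre at its β-carbon, so it is less reactive than the left-hand dienophile. A3 still needs oxidation-state changes at C8′, reduction of C6′=C7′, a Still–Wittig sequence and hydrogenation. That is about twenty steps for a fragment that the polyene route delivers in eight. In the chosen strategy the cycloaddition is used only where the C7 oxygenation pattern calls for it.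

Key step: step 12

Remark on the chemistry: the left decalin is taken as drawn, with the exocyclic methylene on C7. Compounds 4, 7 and 50, tributyl(iodomethyl)stannane and B-methoxy-9-BBN are assumed to be purchasable. Atom labels: C11 on C9; C17 = CH2 on C7; C18 = carboxyl carbon on C4; C20 = carbon on C10; primed labels for the right half.

## Steps

Step 1
Reactants: 1 but-2-yn-1-ol
Product: 3 (Z)-3-iodobut-2-en-1-ol, via cyclic vinylalanate 2 (not isolated)
Conditions: NaAlH2(OCH2CH2OMe)2, THF, 0 → 23 °C; then I2, THF, –78 → 0 °C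
Reagents that add atoms: iodine, II
Why: Hydroxyl-directed trans-hydroalumination puts aluminium on the distal alkyne carbon and iodinolysis with retention gives the Z iodoalkene (iodine cis to CH2OH), which fixes the later Z C3=C4 geometry.

Step 2
Reactants: 3 (Z)-3-iodobut-2-en-1-ol; 4 2-methyl-2-vinyl-1,3-dioxolane
Product: 5 (2Z,4E)-3-methyl-5-(2-methyl-1,3-dioxolan-2-yl)penta-2,4-dien-1-ol
Conditions: Pd(OAc)2 (5 mol%), Bu4NCl, NaHCO3, DMF, 60 °C
Reagents that add atoms: none
Why: Heck reaction under ligand-free phase-transfer conditions; the alkene has no allylic hydrogen, so terminal insertion and β-hydride elimination give the E alkene, the iodide geometry is kept, and the ketone arrives masked for the organometallic steps.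

Step 3
Reactants: 5 (2Z,4E)-3-methyl-5-(2-methyl-1,3-dioxolan-2-yl)penta-2,4-dien-1-ol
Product: 6 (2Z,4E)-3-methyl-5-(2-methyl-1,3-dioxolan-2-yl)penta-2,4-dienal
Conditions: MnO2, CH2Cl2, 23 °C
Reagents that add atoms: none
Why: Neutral allylic oxidation with MnO2 leaves the Z enal and the acid-labile ketal intact; 6 is used at once because Z dienals isomerise on standing.

Step 4
Reactants: 6 (2Z,4E)-3-methyl-5-(2-methyl-1,3-dioxolan-2-yl)penta-2,4-dienal; 7 tributyl(propa-1,2-dien-1-yl)stannane
Product: 8 (4R,5Z,7E)-6-methyl-8-(2-methyl-1,3-dioxolan-2-yl)octa-5,7-dien-1-yn-4-ol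
Conditions: (R)-BINOL (20 mol%), Ti(OiPr)4 (10 mol%), 4 Å MS, CH2Cl2, –20 °C
Reagents that add atoms: none
Why: Catalytic asymmetric propargylation with an allenylstannane (SE2′, BINOL–titanium catalysis of the Keck type); the (R)-ligand is chosen for Re-face addition by analogy with the allylation sense, which gives the (R)-carbinol, the C2 stereocentre that later steers the cycloaddition and delivers C18.

Step 5
Reactants: 8 (4R,5Z,7E)-6-methyl-8-(2-methyl-1,3-dioxolan-2-yl)octa-5,7-dien-1-yn-4-ol
Product: 9 tert-butyldimethylsilyl ether of 8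
Conditions: TBSCl, imidazole, DMF, 23 °C
Reagents that add atoms: tert-butyldimethylsilyl chloride, CC(C)(C)[Si](C)(C)Cl
Why: Standard silylation of the secondary alcohol; the silyl ether blocks the C2 oxygen so that only the C11 hydroxyl directs the hydroalumination in step 7.

Step 6
Reactants: 9 tert-butyldimethylsilyl ether of 8
Product: 11 (5R,6Z,8E)-5-(tert-butyldimethylsilyloxy)-7-methyl-9-(2-methyl-1,3-dioxolan-2-yl)nona-6,8-dien-2-yn-1-ol, via lithium acetylide 10 (not isolated)
Conditions: n-BuLi, THF, –78 °C; then (CH2O)n, –78 → 23 °C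
Reagents that add atoms: formaldehyde (from paraformaldehyde), C=O
Why: Acetylide hydroxymethylation adds C11 and gives the propargylic alcohol needed for directed hydroalumination; the ketal and silyl ether tolerate the base.

Step 7
Reactants: 11 (5R,6Z,8E)-5-(tert-butyldimethylsilyloxy)-7-methyl-9-(2-methyl-1,3-dioxolan-2-yl)nona-6,8-dien-2-yn-1-ol
Product: 13 (2Z,5R,6Z,8E)-3-iodo-5-(tert-butyldimethylsilyloxy)-7-methyl-9-(2-methyl-1,3-dioxolan-2-yl)nona-2,6,8-trien-1-ol, via cyclic vinylalanate 12 (not isolated)
Conditions: NaAlH2(OCH2CH2OMe)2, THF, 0 °C; then I2, THF, –78 → 0 °C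
Reagents that add atoms: iodine, II
Why: Same directed trans-hydroalumination and iodinolysis as step 1; iodine ends on C10 cis to C11, exactly the geometry of the Z alkylidene ester, and the diene is not touched by the hydride.

Step 8
Reactants: 13 (2Z,5R,6Z,8E)-3-iodo-5-(tert-butyldimethylsilyloxy)-7-methyl-9-(2-methyl-1,3-dioxolan-2-yl)nona-2,6,8-trien-1-ol
Product: 14 benzyl ether of 13
Conditions: NaH, BnBr, Bu4NI (cat.), THF, 0 → 23 °C
Reagents that add atoms: benzyl bromide, BrCc1ccccc1
Why: Williamson benzylation; the free hydroxyl would otherwise lactonise in the carbonylation, and the benzyl group is removed later in the hydrogenation step without extra cost.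

Step 9
Reactants: 14 benzyl ether of 13
Product: 15 methyl (2Z,4R,5Z,7E)-2-(2-benzyloxyethylidene)-4-(tert-butyldimethylsilyloxy)-6-methyl-8-(2-methyl-1,3-dioxolan-2-yl)octa-5,7-dienoate
Conditions: Pd(PPh3)2Cl2 (5 mol%), CO (1 atm), MeOH, Et3N, DMF, 50 °C
Reagents that add atoms: carbon monoxide, [C-]#[O+]; methanol, CO
Why: Palladium-catalysed methoxycarbonylation of an alkenyl iodide goes with retention, so the ester ends cis to CH2OBn (Z alkylidene ester) without relying on olefination selectivity.

Step 10
Reactants: 15 methyl (2Z,4R,5Z,7E)-2-(2-benzyloxyethylidene)-4-(tert-butyldimethylsilyloxy)-6-methyl-8-(2-methyl-1,3-dioxolan-2-yl)octa-5,7-dienoate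
Product: 16 methyl (2Z,4R,5Z,7E)-2-(2-benzyloxyethylidene)-4-(tert-butyldimethylsilyloxy)-6-methyl-9-oxodeca-5,7-dienoate
Conditions: PPTS, acetone/H2O (10:1), 23 °C
Reagents that add atoms: water, O
Why: The allylic ketal hydrolyses under mild acid that spares the secondary silyl ether and the enoate.

Step 11
Reactants: 16 methyl (2Z,4R,5Z,7E)-2-(2-benzyloxyethylidene)-4-(tert-butyldimethylsilyloxy)-6-methyl-9-oxodeca-5,7-dienoate
Product: 17 methyl (2Z,4R,5Z,7E)-2-(2-benzyloxyethylidene)-4-(tert-butyldimethylsilyloxy)-6-methyl-9-(triethylsilyloxy)deca-5,7,9-trienoate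
Conditions: TESOTf, Et3N, CH2Cl2, –78 → 0 °C
Reagents that add atoms: triethylsilyl trifluoromethanesulfonate, CC[Si](CC)(CC)OS(=O)(=O)C(F)(F)F
Why: Soft enolisation of the methyl ketone gives the cross-conjugated 2-silyloxydiene; the ester is not enolised under these conditions, and 17 is passed through Et3N-deactivated silica and used directly.

Step 12
Reactants: 17 methyl (2Z,4R,5Z,7E)-2-(2-benzyloxyethylidene)-4-(tert-butyldimethylsilyloxy)-6-methyl-9-(triethylsilyloxy)deca-5,7,9-trienoate
Product: 18 left-decalin cycloadduct (trans-fused; C10 β-CO2Me, C9 β-CH2OBn, C5 α-H, C2 α-OTBS, C3=C4 with 4-methyl, C6=C7 triethylsilyl enol ether)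
Conditions: PhMe (0.005 M), BHT, 130 °C, sealed base-washed tube
Reagents that add atoms: none
Why: Thermal, concerted but asynchronous [4+2] cycloaddition of normal electron demand between the 2-silyloxydiene (C5=C6–C7=C8) and the Z alkylidene ester (C9=C10); the closest known reaction type is the intramolecular Diels–Alder reaction of 1,7,9-decatrienes carrying a 2-silyloxydiene and an ester-activated dienophile. The polarity is matched, since the nucleophilic diene terminus C8 bonds to the ester β-carbon C9 and C5 bonds to C10, the orientation the tether enforces anyway. Ring B closes as the cyclohexene of the cycloadduct (both new bonds lie in it), and ring A closes in the fused mode through the four-atom tether C1–C4, which adopts a half-chair because it holds the Z C3=C4 alkene. C9 and C10 are set relative to each other by the dienophile geometry, because addition is suprafacial and CH2OBn and the ester, cis on the alkene, end cis (both β). C5 is set by the endo-ester transition state with the tether exo, which places H5 trans to the angular ester (trans fusion). The absolute sense follows from C2: the silyloxy group sits pseudo-equatorial in the favoured half-chair, because the pseudo-axial position is 1,3-diaxial to the endo ester, so the C2 oxygen ends trans to the ester. The step thus needs endo over exo closure and one diene face, secured by the ester–diene secondary overlap, the Z dienophile and the C2 substituent; high dilution, a radical inhibitor, base-washed glass and the lowest workable temperature hold back oligomerisation, enol ether loss and the [1,5]-hydrogen shift from C2 to C6 that the Z diene allows.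

Step 13
Reactants: 18 left-decalin cycloadduct
Product: 20 C7 ethylene ketal of the left decalin (C10 CO2Me, C9 CH2OBn, C2 OTBS, C3=C4), via C7 ketone 19 (not isolated)
Conditions: HOCH2CH2OH, PPTS, PhH, 80 °C (Dean–Stark)
Reagents that add atoms: ethylene glycol, OCCO
Why: Protodesilylation of the enol ether releases the C7 ketone, which is ketalised in the same flask; the ketal carries C7 through hydride, strong base and alkyllithium, and no epimerisable centre is α to the ketone.

Step 14
Reactants: 20 C7 ethylene ketal of the left decalin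
Product: 21 C20 primary alcohol (C10 CH2OH)
Conditions: LiAlH4, THF, 0 → 40 °C
Reagents that add atoms: none
Why: Hydride reduction of the hindered angular ester; ketal, silyl and benzyl ethers are inert.

Step 15
Reactants: 21 C20 primary alcohol
Product: 22 C20 aldehyde (C10 CHO)
Conditions: Dess–Martin periodinane, NaHCO3, CH2Cl2, 0 → 23 °C
Reagents that add atoms: none
Why: Buffered oxidation of the neopentyl alcohol to a non-enolisable aldehyde; the C2 oxygen is still silylated and is not oxidised.

Step 16
Reactants: 22 C20 aldehyde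
Product: 23 C20 aldehyde with free C2 α-hydroxyl
Conditions: TBAF, THF, 0 °C
Reagents that add atoms: none
Why: Fluoride desilylation before the hot alkaline reduction, so that step 17 has one defined product; the aldehyde has no α-hydrogen and cannot form a lactol with the trans C2 hydroxyl.

Step 17
Reactants: 23 C20 aldehyde with free C2 α-hydroxyl
Product: 25 left decalin with C10 β-methyl (C2 α-allylic alcohol, C3=C4, C7 ketal, C9 CH2OBn), via C20 hydrazone 24 (not isolated)
Conditions: N2H4·H2O, KOH, (HOCH2CH2)2O, 130 → 195 °C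
Reagents that add atoms: none
Why: Wolff–Kishner reduction (Huang–Minlon procedure) of the angular aldehyde to the methyl group, the classical route to angular methyls; ketal, benzyl ether, allylic alcohol and the trisubstituted alkene are stable to hot alkali under inert gas.

Step 18
Reactants: 25 left decalin with C10 β-methyl
Product: 26 C2 O-(tributylstannyl)methyl ether of 25
Conditions: KH, Bu3SnCH2I, 18-crown-6 (cat.), THF, 0 → 23 °C
Reagents that add atoms: tributyl(iodomethyl)stannane, CCCC[Sn](CCCC)(CCCC)CI
Why: Williamson alkylation of the only free hydroxyl installs the carbanion precursor for the [2,3] shift.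

Step 19
Reactants: 26 C2 O-(tributylstannyl)methyl ether of 25
Product: 28 left decalin with C4 α-CH2OH (C18) and C4 β-methyl and a C2=C3 alkene, via C2 O-lithiomethyl ether 27 (not isolated)
Conditions: n-BuLi, THF, –78 → –20 °C
Reagents that add atoms: none
Why: Tin–lithium exchange gives the α-alkoxymethyllithium, which undergoes the [2,3]-Wittig rearrangement in Still's variant across O–C2–C3=C4; the shift is suprafacial, so C18 bonds to C4 on the α face that held the oxygen, which sets C4 with the carboxyl carbon equatorial and the methyl axial (β).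

Step 20
Reactants: 28 left decalin with C4 α-CH2OH and a C2=C3 alkene
Product: 29 C18 tert-butyldiphenylsilyl ether of 28
Conditions: TBDPSCl, imidazole, DMAP, DMF, 45 °C
Reagents that add atoms: tert-butyldiphenylsilyl chloride, CC(C)(C)[Si](Cl)(c1ccccc1)c1ccccc1
Why: Silylation of the neopentyl alcohol; the robust silyl group survives the acidic ketal cleavage and all later organometallic steps and keeps C18 distinct from C11.

Step 21
Reactants: 29 C18 tert-butyldiphenylsilyl ether of 28
Product: 30 saturated left decalin with free C11 alcohol (C18 OTBDPS, C7 ketal)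
Conditions: H2 (1 atm), Pd(OH)2/C, EtOAc/EtOH, 23 °C
Reagents that add atoms: none
Why: Heterogeneous hydrogenation saturates the cis-disubstituted C2=C3 alkene (no stereocentre forms) and hydrogenolyses the benzyl ether in the same operation; it is placed here because no other alkene is yet present.

Step 22
Reactants: 30 saturated left decalin with free C11 alcohol
Product: 31 C7 ketone (C11 OH, C18 OTBDPS)
Conditions: PPTS, acetone/H2O, 60 °C
Reagents that add atoms: water, O
Why: Acid-catalysed ketal hydrolysis; the equatorial C11 hydroxyl cannot reach C7 to form a hemiketal, and no stereocentre is α to the ketone.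

Step 23
Reactants: 31 C7 ketone
Product: 32 C7 exocyclic methylene (C11 OH, C18 OTBDPS)
Conditions: Ph3PCH3Br, KOt-Bu, THF, 0 → 23 °C
Reagents that add atoms: methyltriphenylphosphonium bromide, C[P+](c1ccccc1)(c1ccccc1)c1ccccc1.[Br-]
Why: Wittig methylenation of an unhindered cyclohexanone with excess ylide to cover the free hydroxyl; done before iodination so that the basic ylide never meets an alkyl iodide.

Step 24
Reactants: 32 C7 exocyclic methylene
Product: 33 C11 iodide of the left decalin
Conditions: I2, PPh3, imidazole, CH2Cl2, 0 → 23 °C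
Reagents that add atoms: iodine, II
Why: Appel-type iodination of the β-branched primary alcohol; the exocyclic alkene and silyl ether are inert.

Step 25
Reactants: 34 prop-2-yn-1-ol
Product: 36 (E)-3-iodo-2-methylprop-2-en-1-ol, via alkenylalane 35 (not isolated)
Conditions: Me3Al, Cp2ZrCl2 (0.25 equiv), CH2Cl2, 0 → 23 °C; then I2, THF, –30 → 0 °C
Reagents that add atoms: trimethylaluminium, C[Al](C)C; iodine, II
Why: Zirconium-catalysed syn-carboalumination (Negishi) adds methyl to the internal carbon and aluminium to the terminus; iodinolysis with retention gives the E iodide.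

Step 26
Reactants: 36 (E)-3-iodo-2-methylprop-2-en-1-ol
Product: 37 (E)-3-iodo-2-methylprop-2-enal
Conditions: MnO2, CH2Cl2, 23 °C
Reagents that add atoms: none
Why: Neutral allylic oxidation with MnO2 keeps the alkene geometry.

Step 27
Reactants: 37 (E)-3-iodo-2-methylprop-2-enal
Product: 38 (E)-1-iodo-2-methylbuta-1,3-diene
Conditions: Ph3PCH3Br, NaHMDS, THF, –78 → 0 °C
Reagents that add atoms: methyltriphenylphosphonium bromide, C[P+](c1ccccc1)(c1ccccc1)c1ccccc1.[Br-]
Why: Wittig methylenation of the enal gives the volatile iododiene, kept and used as a solution.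

Step 28
Reactants: 33 C11 iodide of the left decalin; 38 (E)-1-iodo-2-methylbuta-1,3-diene
Product: 40 left-decalin diene (C9 carries CH2–CH=C(CH3)–CH=CH2, 12E), via lithium B-alkyl-B-methoxy-9-BBN borate 39 (not isolated)
Conditions: t-BuLi (2.1 equiv), B-methoxy-9-BBN, Et2O/THF, –78 → 23 °C; then 38, Pd(dppf)Cl2 (5 mol%), AsPh3, Cs2CO3, DMF/H2O, 23 °C
Reagents that add atoms: none
Why: Iodine–lithium exchange and capture by the borinate give an ate complex that undergoes B-alkyl Suzuki–Miyaura coupling with the alkenyl iodide with retention of the E geometry; the pent-4-enyllithium from 33 does not cyclise.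

Step 29
Reactants: 41 (R)-4-benzyloxazolidin-2-one; 42 acryloyl chloride
Product: 43 (R)-3-acryloyl-4-benzyloxazolidin-2-one
Conditions: Et3N, LiCl, THF, –20 → 23 °C
Reagents that add atoms: none
Why: N-acylation of the oxazolidinone under mild amine/LiCl conditions that avoid polymerisation of the acryloyl unit.

Step 30
Reactants: 40 left-decalin diene; 43 (R)-3-acryloyl-4-benzyloxazolidin-2-one
Product: 44 ring C imide, cis-(12S,14′S) cyclohexene with the acyl oxazolidinone on C14′
Conditions: Et2AlCl (1.4 equiv), CH2Cl2, –78 → –30 °C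
Reagents that add atoms: none
Why: Auxiliary-controlled Diels–Alder reaction of the chelated s-cis N-acryloyl oxazolidinone (Evans); the benzyl group shields one face so the (R)-auxiliary gives (S) at C14′, endo addition of the E diene gives the cis (S) centre at C12, and the C12 alkyl substituent directs the ortho orientation (C12 to C14′, C15 to C15′).

Step 31
Reactants: 44 ring C imide
Product: 45 ring C primary alcohol (CH2OH on C14′)
Conditions: LiBH4, MeOH (1 equiv), THF, 0 °C
Reagents that add atoms: none
Why: Reductive removal of the auxiliary without epimerising C14′; the oxazolidinone is recovered.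

Step 32
Reactants: 45 ring C primary alcohol
Product: 46 ring C aldehyde (CHO on C14′)
Conditions: Dess–Martin periodinane, NaHCO3, CH2Cl2, 0 °C
Reagents that add atoms: none
Why: Buffered, non-basic oxidation keeps the cis, epimerisable C14′ centre; 46 is used without storage.

Step 33
Reactants: 46 ring C aldehyde
Product: 47 ring C terminal alkyne (ethynyl on C14′)
Conditions: Me3SiCHN2, n-BuLi, THF, –78 → 0 °C
Reagents that add atoms: (trimethylsilyl)diazomethane, C[Si](C)(C)C=[N+]=[N-]
Why: Colvin homologation: addition of lithiated silyldiazomethane, Peterson elimination and 1,2-hydrogen shift of the alkylidene carbene give the alkyne at low temperature, avoiding the carbonate/methanol conditions that could epimerise C14′.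

Step 34
Reactants: 47 ring C terminal alkyne
Product: 49 (E)-alkenyl iodide (C14′–C(CH3)=CHI), via alkenyldimethylalane 48 (not isolated)
Conditions: Me3Al, Cp2ZrCl2 (0.3 equiv), CH2Cl2, 0 → 23 °C; then I2, THF, –30 °C
Reagents that add atoms: trimethylaluminium, C[Al](C)C; iodine, II
Why: Zirconium-catalysed syn-carboalumination and iodinolysis with retention give the E trisubstituted alkenyl iodide; the exocyclic and ring alkenes do not carbometalate.

Step 35
Reactants: 50 (2E,6E)-farnesyl acetate
Product: 51 (2E,6E,10E)-12-hydroxy-3,7,11-trimethyldodeca-2,6,10-trienyl acetate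
Conditions: SeO2 (cat.), t-BuOOH, salicylic acid (cat.), CH2Cl2, 23 °C
Reagents that add atoms: tert-butyl hydroperoxide, CC(C)(C)OO
Why: Selenium dioxide allylic oxidation (ene reaction, then [2,3] shift) is selective for the E methyl of the terminal trisubstituted alkene and gives the E allylic alcohol.

Step 36
Reactants: 51 (2E,6E,10E)-12-hydroxy-3,7,11-trimethyldodeca-2,6,10-trienyl acetate
Product: 52 (2E,6E,10R,11R)-10,11-epoxy-12-hydroxy-3,7,11-trimethyldodeca-2,6-dienyl acetate
Conditions: Ti(OiPr)4, D-(–)-diethyl tartrate, t-BuOOH, 4 Å MS, CH2Cl2, –20 °C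
Reagents that add atoms: tert-butyl hydroperoxide, CC(C)(C)OO
Why: Sharpless asymmetric epoxidation touches only the allylic alcohol alkene; the D-tartrate gives the (10R,11R) epoxide, whose C10 centre fixes the absolute sense of the whole right decalin.

Step 37
Reactants: 52 (2E,6E,10R,11R)-10,11-epoxy-12-hydroxy-3,7,11-trimethyldodeca-2,6-dienyl acetate
Product: 53 12-O-tert-butyldimethylsilyl ether of 52
Conditions: TBSCl, imidazole, CH2Cl2, 23 °C
Reagents that add atoms: tert-butyldimethylsilyl chloride, CC(C)(C)[Si](C)(C)Cl
Why: Silylation of the primary alcohol, which becomes the protected C18′ carboxyl carbon.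

Step 38
Reactants: 53 12-O-tert-butyldimethylsilyl ether of 52
Product: 54 right decalin (3′α-hydroxy, 4′β-CH2OTBS, 4′α-methyl, 5′β-H, 8′(17′)-methylene, 9′α-CH2OAc, 10′α-methyl)
Conditions: Cp2TiCl2 (2.5 equiv), Mn, THF, 23 °C
Reagents that add atoms: none
Why: Cp2TiCl (trivalent titanium), formed in the flask, opens the epoxide by homolysis at the tertiary carbon; the radical closes rings A′ and B′ by two 6-endo additions through chair transition states with the titanoxy group equatorial, and the tertiary C8′ radical is trapped by a second Cp2TiCl and loses β-hydride from the methyl group to give the exocyclic alkene. The (R) carbinol carbon sets C5′, C9′ and C10′ in the ent sense and the E-derived CH2OTBS ends equatorial (β) on C4′; this is a known titanocene epoxypolyene cyclisation, of moderate expected efficiency, acceptable at this early stage.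

Step 39
Reactants: 54 right decalin 3′-alcohol
Product: 55 3′-O-(imidazol-1-ylthiocarbonyl) derivative of 54
Conditions: 1,1′-thiocarbonyldiimidazole, DMAP, ClCH2CH2Cl, 70 °C
Reagents that add atoms: 1,1′-thiocarbonyldiimidazole, S=C(n1ccnc1)n1ccnc1
Why: Thioacylation of the hindered equatorial secondary alcohol prepares the radical deoxygenation.

Step 40
Reactants: 55 3′-O-(imidazol-1-ylthiocarbonyl) derivative of 54
Product: 56 3′-deoxy right decalin (9′α-CH2OAc, 4′β-CH2OTBS)
Conditions: Bu3SnH, AIBN, PhMe, 110 °C
Reagents that add atoms: none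
Why: Barton–McCombie deoxygenation; the secondary C3′ radical has no alkene within reach and no β leaving group, so it is simply reduced.

Step 41
Reactants: 56 3′-deoxy right decalin acetate
Product: 57 right decalin C11′ alcohol
Conditions: K2CO3, MeOH, 23 °C
Reagents that add atoms: none
Why: Mild methanolysis of the acetate; the neopentyl silyl ether is stable.

Step 42
Reactants: 57 right decalin C11′ alcohol
Product: 58 right decalin C11′ iodide
Conditions: I2, PPh3, imidazole, CH2Cl2, 0 → 23 °C
Reagents that add atoms: iodine, II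
Why: Appel-type iodination of the β-branched primary alcohol, as in step 24.

Step 43
Reactants: 58 right decalin C11′ iodide; 49 (E)-alkenyl iodide
Product: 60 fully assembled skeleton with C18 OTBDPS and C18′ OTBS, via lithium B-alkyl-B-methoxy-9-BBN borate 59 (not isolated)
Conditions: t-BuLi (2.1 equiv), B-methoxy-9-BBN, Et2O/THF, –78 → 23 °C; then 49, Pd(dppf)Cl2 (5 mol%), AsPh3, Cs2CO3, DMF/H2O, 23 °C
Reagents that add atoms: none
Why: B-alkyl Suzuki–Miyaura coupling through the ate complex forms C11′–C12′ with retention of the E alkene and touches no stereocentre; the homoallylic lithium intermediate is captured by boron before it can rearrange.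

Step 44
Reactants: 60 fully assembled bis-silyl ether
Product: 61 C18,C18′ diol
Conditions: TBAF, THF, 50 °C
Reagents that add atoms: none
Why: Fluoride cleaves both neopentyl silyl ethers in one operation; the four alkenes are inert.

Step 45
Reactants: 61 C18,C18′ diol
Product: 62 C18,C18′ dialdehyde
Conditions: Dess–Martin periodinane, NaHCO3, CH2Cl2, 23 °C
Reagents that add atoms: none
Why: Oxidation of both neopentyl alcohols to non-enolisable aldehydes under buffered conditions that do not isomerise the exocyclic alkenes.

Step 46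
Reactants: 62 C18,C18′ dialdehyde
Product: 63 target diacid
Conditions: NaClO2, NaH2PO4, 2-methylbut-2-ene, t-BuOH/H2O, 23 °C
Reagents that add atoms: sodium chlorite, [Na+].[O-]Cl=O
Why: Pinnick oxidation converts hindered aldehydes to acids; excess 2-methylbut-2-ene scavenges hypochlorous acid so the alkenes are spared.

## Compound list

1 | but-2-yn-1-ol | CC#CCO | starting material
2 | sodium cyclic vinylalanate from 1 (not isolated) | COCCO[Al-]1(OCCOC)OCC=C1C.[Na+] | intermediate
3 | (Z)-3-iodobut-2-en-1-ol | OC/C=C(C)\I | intermediate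
4 | 2-methyl-2-vinyl-1,3-dioxolane | C=CC1(C)OCCO1 | starting material
5 | (2Z,4E)-3-methyl-5-(2-methyl-1,3-dioxolan-2-yl)penta-2,4-dien-1-ol | OC/C=C(C)\C=C\C1(C)OCCO1 | intermediate
6 | (2Z,4E)-3-methyl-5-(2-methyl-1,3-dioxolan-2-yl)penta-2,4-dienal | O=C/C=C(C)\C=C\C1(C)OCCO1 | intermediate
7 | tributyl(propa-1,2-dien-1-yl)stannane | C=C=C[Sn](CCCC)(CCCC)CCCC | starting material
8 | (4R,5Z,7E)-6-methyl-8-(2-methyl-1,3-dioxolan-2-yl)octa-5,7-dien-1-yn-4-ol | C#CC[C@@H](O)/C=C(C)\C=C\C1(C)OCCO1 | intermediate
9 | tert-butyldimethylsilyl ether of 8 | C#CC[C@@H](O[Si](C)(C)C(C)(C)C)/C=C(C)\C=C\C1(C)OCCO1 | intermediate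
10 | lithium acetylide of 9 (not isolated) | [Li]C#CC[C@@H](O[Si](C)(C)C(C)(C)C)/C=C(C)\C=C\C1(C)OCCO1 | intermediate
11 | (5R,6Z,8E)-5-(tert-butyldimethylsilyloxy)-7-methyl-9-(2-methyl-1,3-dioxolan-2-yl)nona-6,8-dien-2-yn-1-ol | OCC#CC[C@@H](O[Si](C)(C)C(C)(C)C)/C=C(C)\C=C\C1(C)OCCO1 | intermediate
12 | sodium cyclic vinylalanate from 11 (not isolated) | COCCO[Al-]1(OCCOC)OCC=C1C[C@@H](O[Si](C)(C)C(C)(C)C)/C=C(C)\C=C\C2(C)OCCO2.[Na+] | intermediate
13 | (2Z,5R,6Z,8E)-3-iodo-5-(tert-butyldimethylsilyloxy)-7-methyl-9-(2-methyl-1,3-dioxolan-2-yl)nona-2,6,8-trien-1-ol | OC/C=C(\I)C[C@@H](O[Si](C)(C)C(C)(C)C)/C=C(C)\C=C\C1(C)OCCO1 | intermediate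
14 | benzyl ether of 13 | c1ccccc1COC/C=C(\I)C[C@@H](O[Si](C)(C)C(C)(C)C)/C=C(C)\C=C\C2(C)OCCO2 | intermediate
15 | methyl (2Z,4R,5Z,7E)-2-(2-benzyloxyethylidene)-4-(tert-butyldimethylsilyloxy)-6-methyl-8-(2-methyl-1,3-dioxolan-2-yl)octa-5,7-dienoate | c1ccccc1COC/C=C(\C(=O)OC)C[C@@H](O[Si](C)(C)C(C)(C)C)/C=C(C)\C=C\C2(C)OCCO2 | intermediate
16 | methyl (2Z,4R,5Z,7E)-2-(2-benzyloxyethylidene)-4-(tert-butyldimethylsilyloxy)-6-methyl-9-oxodeca-5,7-dienoate | c1ccccc1COC/C=C(\C(=O)OC)C[C@@H](O[Si](C)(C)C(C)(C)C)/C=C(C)\C=C\C(C)=O | intermediate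
17 | methyl (2Z,4R,5Z,7E)-2-(2-benzyloxyethylidene)-4-(tert-butyldimethylsilyloxy)-6-methyl-9-(triethylsilyloxy)deca-5,7,9-trienoate | c1ccccc1COC/C=C(\C(=O)OC)C[C@@H](O[Si](C)(C)C(C)(C)C)/C=C(C)\C=C\C(O[Si](CC)(CC)CC)=C | intermediate
18 | left-decalin cycloadduct (C10 β-CO2Me, C9 β-CH2OBn, C5 α-H, C2 α-OTBS, C3=C4, C6=C7 triethylsilyl enol ether) | CC[Si](CC)(CC)OC1C[C@H](COCc2ccccc2)[C@@]2(C(=O)OC)C[C@@H](O[Si](C)(C)C(C)(C)C)C=C(C)[C@@H]2C=1 | intermediate
19 | C7 ketone from 18 (not isolated) | O=C1C[C@H](COCc2ccccc2)[C@@]2(C(=O)OC)C[C@@H](O[Si](C)(C)C(C)(C)C)C=C(C)[C@@H]2C1 | intermediate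
20 | C7 ethylene ketal of 19 | C1COC2(O1)C[C@H](COCc3ccccc3)[C@@]4(C(=O)OC)C[C@@H](O[Si](C)(C)C(C)(C)C)C=C(C)[C@@H]4C2 | intermediate
21 | C20 primary alcohol (C10 CH2OH) | C1COC2(O1)C[C@H](COCc3ccccc3)[C@@]4(CO)C[C@@H](O[Si](C)(C)C(C)(C)C)C=C(C)[C@@H]4C2 | intermediate
22 | C20 aldehyde (C10 CHO) | C1COC2(O1)C[C@H](COCc3ccccc3)[C@@]4(C=O)C[C@@H](O[Si](C)(C)C(C)(C)C)C=C(C)[C@@H]4C2 | intermediate
23 | C20 aldehyde with free C2 α-hydroxyl | C1COC2(O1)C[C@H](COCc3ccccc3)[C@@]4(C=O)C[C@@H](O)C=C(C)[C@@H]4C2 | intermediate
24 | C20 hydrazone of 23 (not isolated) | C1COC2(O1)C[C@H](COCc3ccccc3)[C@@]4(C=NN)C[C@@H](O)C=C(C)[C@@H]4C2 | intermediate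
25 | left decalin with C10 β-methyl, C2 α-OH, C3=C4, C7 ketal, C9 β-CH2OBn | C1COC2(O1)C[C@H](COCc3ccccc3)[C@@]4(C)C[C@@H](O)C=C(C)[C@@H]4C2 | intermediate
26 | C2 O-(tributylstannyl)methyl ether of 25 | C1COC2(O1)C[C@H](COCc3ccccc3)[C@@]4(C)C[C@@H](OC[Sn](CCCC)(CCCC)CCCC)C=C(C)[C@@H]4C2 | intermediate
27 | C2 O-lithiomethyl ether (not isolated) | C1COC2(O1)C[C@H](COCc3ccccc3)[C@@]4(C)C[C@@H](OC[Li])C=C(C)[C@@H]4C2 | intermediate
28 | left decalin with C4 α-CH2OH, C4 β-methyl, C2=C3 | C1COC2(O1)C[C@H](COCc3ccccc3)[C@@]4(C)CC=C[C@@](C)(CO)[C@@H]4C2 | intermediate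
29 | C18 tert-butyldiphenylsilyl ether of 28 | C1COC2(O1)C[C@H](COCc3ccccc3)[C@@]4(C)CC=C[C@@](C)(CO[Si](c5ccccc5)(c6ccccc6)C(C)(C)C)[C@@H]4C2 | intermediate
30 | saturated left decalin, C11 OH, C18 OTBDPS, C7 ketal | C1COC2(O1)C[C@H](CO)[C@@]3(C)CCC[C@@](C)(CO[Si](c4ccccc4)(c5ccccc5)C(C)(C)C)[C@@H]3C2 | intermediate
31 | C7 ketone, C11 OH, C18 OTBDPS | O=C1C[C@H](CO)[C@@]2(C)CCC[C@@](C)(CO[Si](c3ccccc3)(c4ccccc4)C(C)(C)C)[C@@H]2C1 | intermediate
32 | C7 methylene, C11 OH, C18 OTBDPS | C=C1C[C@H](CO)[C@@]2(C)CCC[C@@](C)(CO[Si](c3ccccc3)(c4ccccc4)C(C)(C)C)[C@@H]2C1 | intermediate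
33 | C11 iodide of the left decalin | C=C1C[C@H](CI)[C@@]2(C)CCC[C@@](C)(CO[Si](c3ccccc3)(c4ccccc4)C(C)(C)C)[C@@H]2C1 | intermediate
34 | prop-2-yn-1-ol | C#CCO | starting material
35 | alkenylalane from 34 (not isolated) | C[Al](C)OC/C(C)=C/[Al](C)C | intermediate
36 | (E)-3-iodo-2-methylprop-2-en-1-ol | OC/C(C)=C/I | intermediate
37 | (E)-3-iodo-2-methylprop-2-enal | O=C/C(C)=C/I | intermediate
38 | (E)-1-iodo-2-methylbuta-1,3-diene | C=C/C(C)=C/I | intermediate
39 | lithium B-alkyl-B-methoxy-9-BBN borate from 33 (not isolated) | C=C1C[C@H](C[B-]3(OC)C4CCCC3CCC4)[C@@]2(C)CCC[C@@](C)(CO[Si](c5ccccc5)(c6ccccc6)C(C)(C)C)[C@@H]2C1.[Li+] | intermediate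
40 | left-decalin (12E)-diene | C=C1C[C@H](C/C=C(C)/C=C)[C@@]2(C)CCC[C@@](C)(CO[Si](c3ccccc3)(c4ccccc4)C(C)(C)C)[C@@H]2C1 | intermediate
41 | (R)-4-benzyloxazolidin-2-one | O=C1OC[C@@H](Cc2ccccc2)N1 | starting material
42 | acryloyl chloride | C=CC(=O)Cl | starting material
43 | (R)-3-acryloyl-4-benzyloxazolidin-2-one | C=CC(=O)N1[C@H](Cc2ccccc2)COC1=O | intermediate
44 | ring C imide, cis-(12S,14′S) | C=C1C[C@H](C[C@@H]3C(C)=CCC[C@@H]3C(=O)N4[C@H](Cc5ccccc5)COC4=O)[C@@]2(C)CCC[C@@](C)(CO[Si](c6ccccc6)(c7ccccc7)C(C)(C)C)[C@@H]2C1 | intermediate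
45 | ring C primary alcohol | C=C1C[C@H](C[C@@H]3C(C)=CCC[C@@H]3CO)[C@@]2(C)CCC[C@@](C)(CO[Si](c4ccccc4)(c5ccccc5)C(C)(C)C)[C@@H]2C1 | intermediate
46 | ring C aldehyde | C=C1C[C@H](C[C@@H]3C(C)=CCC[C@@H]3C=O)[C@@]2(C)CCC[C@@](C)(CO[Si](c4ccccc4)(c5ccccc5)C(C)(C)C)[C@@H]2C1 | intermediate
47 | ring C terminal alkyne | C=C1C[C@H](C[C@@H]3C(C)=CCC[C@@H]3C#C)[C@@]2(C)CCC[C@@](C)(CO[Si](c4ccccc4)(c5ccccc5)C(C)(C)C)[C@@H]2C1 | intermediate
48 | alkenyldimethylalane from 47 (not isolated) | C=C1C[C@H](C[C@@H]3C(C)=CCC[C@@H]3/C(C)=C/[Al](C)C)[C@@]2(C)CCC[C@@](C)(CO[Si](c4ccccc4)(c5ccccc5)C(C)(C)C)[C@@H]2C1 | intermediate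
49 | (E)-alkenyl iodide (C14′–C(CH3)=CHI) | C=C1C[C@H](C[C@@H]3C(C)=CCC[C@@H]3/C(C)=C/I)[C@@]2(C)CCC[C@@](C)(CO[Si](c4ccccc4)(c5ccccc5)C(C)(C)C)[C@@H]2C1 | intermediate
50 | (2E,6E)-farnesyl acetate | CC(=O)OC/C=C(C)/CC/C=C(C)/CCC=C(C)C | starting material
51 | (2E,6E,10E)-12-hydroxy-3,7,11-trimethyldodeca-2,6,10-trienyl acetate | CC(=O)OC/C=C(C)/CC/C=C(C)/CC/C=C(C)/CO | intermediate
52 | (2E,6E,10R,11R)-10,11-epoxy-12-hydroxy-3,7,11-trimethyldodeca-2,6-dienyl acetate | CC(=O)OC/C=C(C)/CC/C=C(C)/CC[C@H]1O[C@]1(C)CO | intermediate
53 | 12-O-tert-butyldimethylsilyl ether of 52 | CC(=O)OC/C=C(C)/CC/C=C(C)/CC[C@H]1O[C@]1(C)CO[Si](C)(C)C(C)(C)C | intermediate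
54 | right decalin, 3′α-OH, 4′β-CH2OTBS, 8′(17′)-ene, 9′α-CH2OAc | CC(=O)OC[C@@H]1C(=C)CC[C@H]2[C@@]1(C)CC[C@@H](O)[C@]2(C)CO[Si](C)(C)C(C)(C)C | intermediate
55 | 3′-O-(imidazol-1-ylthiocarbonyl) derivative of 54 | CC(=O)OC[C@@H]1C(=C)CC[C@H]2[C@@]1(C)CC[C@@H](OC(=S)n3ccnc3)[C@]2(C)CO[Si](C)(C)C(C)(C)C | intermediate
56 | 3′-deoxy right decalin acetate | CC(=O)OC[C@@H]1C(=C)CC[C@H]2[C@@]1(C)CCC[C@]2(C)CO[Si](C)(C)C(C)(C)C | intermediate
57 | right decalin C11′ alcohol | OC[C@@H]1C(=C)CC[C@H]2[C@@]1(C)CCC[C@]2(C)CO[Si](C)(C)C(C)(C)C | intermediate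
58 | right decalin C11′ iodide | IC[C@@H]1C(=C)CC[C@H]2[C@@]1(C)CCC[C@]2(C)CO[Si](C)(C)C(C)(C)C | intermediate
59 | lithium B-alkyl-B-methoxy-9-BBN borate from 58 (not isolated) | CO[B-]1(C[C@@H]2C(=C)CC[C@H]3[C@@]2(C)CCC[C@]3(C)CO[Si](C)(C)C(C)(C)C)C2CCCC1CCC2.[Li+] | intermediate
60 | assembled skeleton, C18 OTBDPS, C18′ OTBS | C=C1C[C@H](C[C@@H]2C(C)=CCC[C@@H]2/C(C)=C/C[C@@H]2C(=C)CC[C@H]3[C@@]2(C)CCC[C@]3(C)CO[Si](C)(C)C(C)(C)C)[C@@]2(C)CCC[C@@](C)(CO[Si](c3ccccc3)(c3ccccc3)C(C)(C)C)[C@@H]2C1 | intermediate
61 | C18,C18′ diol | C=C1C[C@H](C[C@@H]2C(C)=CCC[C@@H]2/C(C)=C/C[C@@H]2C(=C)CC[C@H]3[C@@]2(C)CCC[C@]3(C)CO)[C@@]2(C)CCC[C@@](C)(CO)[C@@H]2C1 | intermediate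
62 | C18,C18′ dialdehyde | C=C1C[C@H](C[C@@H]2C(C)=CCC[C@@H]2/C(C)=C/C[C@@H]2C(=C)CC[C@H]3[C@@]2(C)CCC[C@]3(C)C=O)[C@@]2(C)CCC[C@@](C)(C=O)[C@@H]2C1 | intermediate
63 | target diacid | C=C1C[C@H](C[C@@H]2C(C)=CCC[C@@H]2/C(C)=C/C[C@@H]2C(=C)CC[C@H]3[C@@]2(C)CCC[C@]3(C)C(=O)O)[C@@]2(C)CCC[C@@](C)(C(=O)O)[C@@H]2C1 | target

## Step count and least certain steps

Total: 46 steps. Longest linear sequence: 34 steps (steps 1–24, 28, 30–34, 43–46). The side branches are steps 25–27 (iododiene 38), step 29 (acrylimide 43) and steps 35–42 (right decalin 58).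

**Step 12 (key step).** The most likely failures are a thermal [1,5]-hydrogen shift from C2 to C6 through the Z diene before cycloaddition, competing closure through the exo-ester transition state to the cis-fused isomer, and loss of the enol ether on hot glass. Fallback, setting out from 16: LiHMDS in THF at –78 → 0 °C forms the lithium cross-conjugated dienolate F1, which should close both bonds at low temperature as an intramolecular double Michael reaction (enolate-accelerated cycloaddition), outside the temperature window of the hydrogen shift. Protonation gives ketone 19, which is ketalised as in step 13 and rejoins the route at 20.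

**Step 19.** The [2,3] shift may be outrun by simple protonation of the carbanion or by a [1,2] shift, because the pseudo-equatorial C2–O bond is poorly aligned with the alkene in the trans-fused half-chair. Fallback, setting out from 25: a Johnson–Claisen rearrangement (triethyl orthoacetate, propionic acid, 140 °C) delivers carbon to the same α face of C4 through a [3,3] shift and gives the ethyl ester F2. The extra carbon is then excised: enolate hydroxylation (KHMDS, 2-(phenylsulfonyl)-3-phenyloxaziridine) gives the α-hydroxy ester F3, LiAlH4 gives the 1,2-diol F4, NaIO4 gives the C18 aldehyde F5, and NaBH4 returns alcohol 28.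

**Step 30.** Regiocontrol may be eroded, because the C13 methyl directs opposite to the C12 substituent, and the strong aluminium Lewis acid may ionise the exocyclic alkene or the diene. Fallback, setting out from 40: the reaction is run under catalyst control with 2,2,2-trifluoroethyl acrylate and a proline-derived chiral oxazaborolidinium triflimide (enantiomer matched to the (12S,14′S) adduct) at –78 °C. This gives the cis trifluoroethyl ester F6, which LiAlH4 reduces to alcohol 45.

**Step 4.** The Lewis acid may isomerise the Z enal or open the ketal, and face selectivity on a doubly unsaturated aldehyde may be modest. Fallback, setting out from 6: a catalytic asymmetric Mukaiyama acetate aldol reaction (1-methoxy-1-(trimethylsilyloxy)ethene, Ti(OiPr)4 with a BINOL-derived Schiff-base ligand) gives the methyl (R)-β-hydroxy ester F7. Silylation (TBSCl, imidazole) gives F8, DIBAL-H at –78 °C gives the aldehyde F9, and Colvin homologation as in step 33 gives alkyne 9.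

## Further compounds

F1 | step 12 | lithium cross-conjugated dienolate of 16 | c1ccccc1COC/C=C(\C(=O)OC)C[C@@H](O[Si](C)(C)C(C)(C)C)/C=C(C)\C=C\C(O[Li])=C
F2 | step 19 | ethyl ester from Johnson–Claisen rearrangement of 25 (C4 α-CH2CO2Et, C2=C3) | C1COC2(O1)C[C@H](COCc3ccccc3)[C@@]4(C)CC=C[C@@](C)(CC(=O)OCC)[C@@H]4C2
F3 | step 19 | α-hydroxy ester from F2 | C1COC2(O1)C[C@H](COCc3ccccc3)[C@@]4(C)CC=C[C@@](C)(C(O)C(=O)OCC)[C@@H]4C2
F4 | step 19 | 1,2-diol from F3 | C1COC2(O1)C[C@H](COCc3ccccc3)[C@@]4(C)CC=C[C@@](C)(C(O)CO)[C@@H]4C2
F5 | step 19 | C18 aldehyde from F4 | C1COC2(O1)C[C@H](COCc3ccccc3)[C@@]4(C)CC=C[C@@](C)(C=O)[C@@H]4C2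
F6 | step 30 | ring C 2,2,2-trifluoroethyl ester, cis-(12S,14′S) | C=C1C[C@H](C[C@@H]3C(C)=CCC[C@@H]3C(=O)OCC(F)(F)F)[C@@]2(C)CCC[C@@](C)(CO[Si](c4ccccc4)(c5ccccc5)C(C)(C)C)[C@@H]2C1
F7 | step 4 | methyl (3R,4Z,6E)-3-hydroxy-5-methyl-7-(2-methyl-1,3-dioxolan-2-yl)hepta-4,6-dienoate | COC(=O)C[C@@H](O)/C=C(C)\C=C\C1(C)OCCO1
F8 | step 4 | tert-butyldimethylsilyl ether of F7 | COC(=O)C[C@@H](O[Si](C)(C)C(C)(C)C)/C=C(C)\C=C\C1(C)OCCO1
F9 | step 4 | (3R,4Z,6E)-3-(tert-butyldimethylsilyloxy)-5-methyl-7-(2-methyl-1,3-dioxolan-2-yl)hepta-4,6-dienal | O=CC[C@@H](O[Si](C)(C)C(C)(C)C)/C=C(C)\C=C\C1(C)OCCO1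
A1 | alternative 1 | bis(hydroxymethyl) skeleton with C2=C3 and C2′=C3′ alkenes and C7, C8′ dimethyl ketals | COC1(OC)C[C@H](C[C@@H]2C(C)=CCC[C@@H]2/C(C)=C/C[C@@H]2C(OC)(OC)CC[C@H]3[C@@]2(C)CC=C[C@]3(C)CO)[C@@]2(C)CC=C[C@@](C)(CO)[C@@H]2C1
A2 | alternative 2 | full skeleton with C3′ hydroxyl, C4′ silyloxymethyl and C18 methyl ester | C=C1C[C@H](C[C@@H]2C(C)=CCC[C@@H]2/C(C)=C/C[C@@H]2C(=C)CC[C@H]3[C@@]2(C)CC[C@@H](O)[C@]3(C)CO[Si](C)(C)C(C)(C)C)[C@@]2(C)CCC[C@@](C)(C(=O)OC)[C@@H]2C1
A3 | alternative 3 | right decalin cycloadduct with C9′ ester, C8′ OTES, C2′ OTBS | COC(=O)[C@@H]1[C@H](O[Si](CC)(CC)CC)C=C[C@H]2[C@@]1(C)C[C@H](O[Si](C)(C)C(C)(C)C)C=C2C
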